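## Retrosynthetic overview

1. The target, an ent-labdane (labdane numbering), is traced back to a tricyclic 6-oxo-labd-7-ene carrying a 2,3-acetonide, a C19 silyl ether and a C15 tert-butyl ester. The extra C6 oxygen is removed by Luche reduction, acetylation and palladium-catalysed reduction of the allylic acetate.
2. Key disconnection: C5–C10 and C7=C8 together. Both rings of the decalin open to an acyclic methyl ketone/enone, C7H3–C6(=O)–C5H2–C4 … C1H2–C10(Me)=C9(R)–C8(=O)–C17H3, closed forward by a base-mediated Michael/aldol-condensation cascade.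
3. Enabling feature: in ring B one carbonyl at C6 makes both C5 and C7 nucleophilic, while C10–C9–C8 is an enone (C10 β-carbon, C8 carbonyl). C5–C10 is the ring-fusion bond, so the first bond also closes ring A. The cis-2,3-diol, locked as a dioxolane, and the quaternary C4 pre-fold the chain and relay configuration to C10, C5 and C9.
4. The acyclic precursor is assembled from diethyl (R)-malate (C2–C4, C18, C19, C5–C7; two Fráter–Seebach alkylations relay C3 to C4), a propargyl unit (C1, C10, C9; Felkin–Anh addition sets C2), acetyl and methyl reagents (C8/C17, C20), and (S)-monomethyl 3-methylglutarate (C11–C16, joined by Negishi coupling).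
5. Ring order: temporary dioxolane on C2/C3 first, then rings A and B in one operation, dioxolane removed last.

Key step: step 16

Assumption: labdane numbering (C1–C10 decalin, C11–C16 side chain, C17 on C8, C18 and C19 on C4, C20 on C10) is used for all intermediates, and diethyl (R)-malate and (S)-monomethyl 3-methylglutarate are taken as purchasable single enantiomers.

## Route

Step 1
Reactants: 1 (S)-5-methoxy-3-methyl-5-oxopentanoic acid
Product: 2 1-tert-butyl 5-methyl (3R)-3-methylpentanedioate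
Conditions: t-BuOC(=NH)CCl3, BF3·OEt2 (cat.), CH2Cl2/cyclohexane, 23 °C
Reagents that add atoms: tert-butyl 2,2,2-trichloroacetimidate, CC(C)(C)OC(=N)C(Cl)(Cl)Cl
Why: Acid-catalysed O-alkylation of the free acid by the trichloroacetimidate (tert-butyl cation transfer) should esterify without touching the methyl ester or the stereocentre.

Step 2
Reactants: 2 1-tert-butyl 5-methyl (3R)-3-methylpentanedioate
Product: 3 tert-butyl (3R)-5-hydroxy-3-methylpentanoate
Conditions: LiBH4, THF, 0 → 23 °C
Reagents that add atoms: none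
Why: Chemoselective borohydride reduction of the methyl ester in the presence of the hindered tert-butyl ester should give the primary alcohol and leave C13 untouched.

Step 3
Reactants: 3 tert-butyl (3R)-5-hydroxy-3-methylpentanoate
Product: 4 tert-butyl (3S)-5-iodo-3-methylpentanoate
Conditions: I2, PPh3, imidazole, CH2Cl2, 0 °C
Reagents that add atoms: iodine, II
Why: Appel-type iodination proceeds by SN2 displacement of the oxyphosphonium group at the primary carbon and tolerates the tert-butyl ester.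

Step 4
Reactants: 5 diethyl (2R)-2-hydroxybutanedioate (diethyl (R)-malate)
Product: 7 diethyl (2R,3S)-2-hydroxy-3-methylbutanedioate, via dilithium alkoxide enolate 6 (not isolated)
Conditions: LiN(i-Pr)2 (2.2 equiv), THF, −78 → −20 °C; MeI, −78 → 0 °C
Reagents that add atoms: iodomethane, CI
Why: Fráter–Seebach alkylation, in which the chelated dilithium alkoxide enolate is methylated anti to the alkoxide, so the bought (2R) centre sets the new (3S) centre.

Step 5
Reactants: 7 diethyl (2R,3S)-2-hydroxy-3-methylbutanedioate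
Product: 9 diethyl (2R,3S)-2-hydroxy-3-methyl-3-(prop-2-en-1-yl)butanedioate, via dilithium alkoxide enolate 8 (not isolated)
Conditions: LiN(i-Pr)2 (2.2 equiv), THF, −78 → −20 °C; allyl bromide, DMPU, −78 → 0 °C
Reagents that add atoms: allyl bromide, C=CCBr
Why: A second Fráter–Seebach alkylation of the re-formed chelated dianion again takes the electrophile anti to the alkoxide, so the quaternary centre (later C4) forms with allyl anti and methyl syn to the C3 oxygen.

Step 6
Reactants: 9 diethyl (2R,3S)-2-hydroxy-3-methyl-3-(prop-2-en-1-yl)butanedioate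
Product: 10 diethyl (2R,3S)-2-[(2-methoxypropan-2-yl)oxy]-3-methyl-3-(prop-2-en-1-yl)butanedioate
Conditions: 2-methoxypropene, PPTS (cat.), CH2Cl2, 0 °C
Reagents that add atoms: 2-methoxypropene, COC(C)=C
Why: Acid-catalysed addition of the alcohol to the enol ether (mixed-acetal protection) gives a base-stable group whose central carbon later becomes the acetonide carbon.

Step 7
Reactants: 10 diethyl (2R,3S)-2-[(2-methoxypropan-2-yl)oxy]-3-methyl-3-(prop-2-en-1-yl)butanedioate
Product: 11 ethyl (2S,3R)-3-[(2-methoxypropan-2-yl)oxy]-2-methyl-4-oxo-2-(prop-2-en-1-yl)butanoate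
Conditions: i-Bu2AlH (1.1 equiv), CH2Cl2, −78 °C; Rochelle salt
Reagents that add atoms: none
Why: Partial reduction of the α-alkoxy ester should stop at the chelated tetrahedral aluminium acetal at −78 °C, while the ester on the quaternary carbon is too hindered to react (chemoselective DIBAL-H reduction).

Step 8
Reactants: 11 ethyl (2S,3R)-3-[(2-methoxypropan-2-yl)oxy]-2-methyl-4-oxo-2-(prop-2-en-1-yl)butanoate
Product: 12 ethyl (2S,3R,4S)-4-hydroxy-3-[(2-methoxypropan-2-yl)oxy]-2-methyl-2-(prop-2-en-1-yl)hept-6-ynoate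
Conditions: allenylboronic acid pinacol ester, toluene, 23 → 50 °C; aq. NaHCO3
Reagents that add atoms: allenylboronic acid pinacol ester, C=C=CB1OC(C)(C)C(C)(C)O1
Why: Allenylboronate propargylation (SE2' addition through a six-membered transition state) should follow the polar Felkin–Anh model, with attack anti to the C3–O bond and past the hydrogen rather than the quaternary carbon, giving the 2,3-anti alcohol (C2 S in labdane numbering).

Step 9
Reactants: 12 ethyl (2S,3R,4S)-4-hydroxy-3-[(2-methoxypropan-2-yl)oxy]-2-methyl-2-(prop-2-en-1-yl)hept-6-ynoate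
Product: 13 (2R,3R,4S)-3-[(2-methoxypropan-2-yl)oxy]-2-methyl-2-(prop-2-en-1-yl)hept-6-yne-1,4-diol
Conditions: LiAlH4, THF, 0 °C
Reagents that add atoms: none
Why: Hydride reduction of the hindered ester to the primary alcohol leaves alkyne, alkene and mixed acetal intact, and any γ-lactone formed from 12 on standing converges on the same diol.

Step 10
Reactants: 13 (2R,3R,4S)-3-[(2-methoxypropan-2-yl)oxy]-2-methyl-2-(prop-2-en-1-yl)hept-6-yne-1,4-diol
Product: 14 (2R,3R,4S)-1-[(tert-butyldimethylsilyl)oxy]-3-[(2-methoxypropan-2-yl)oxy]-2-methyl-2-(prop-2-en-1-yl)hept-6-yn-4-ol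
Conditions: TBSCl, imidazole, CH2Cl2, 0 °C
Reagents that add atoms: tert-butyldimethylsilyl chloride, CC(C)(C)[Si](C)(C)Cl
Why: Silyl ether formation should be selective for the primary hydroxyl over the secondary one, which is flanked by the acetal-bearing carbon.

Step 11
Reactants: 14 (2R,3R,4S)-1-[(tert-butyldimethylsilyl)oxy]-3-[(2-methoxypropan-2-yl)oxy]-2-methyl-2-(prop-2-en-1-yl)hept-6-yn-4-ol
Product: 15 tert-butyl{[(2R)-2-[(4R,5S)-2,2-dimethyl-5-(prop-2-yn-1-yl)-1,3-dioxolan-4-yl]-2-methylpent-4-en-1-yl]oxy}dimethylsilane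
Conditions: PPTS (cat.), CH2Cl2, 23 °C
Reagents that add atoms: none
Why: Intramolecular transacetalization, in which the C2 hydroxyl captures the oxocarbenium ion from the mixed acetal and methanol is expelled, gives the cis-dioxolane without change at C2 or C3.

Step 12
Reactants: 15 tert-butyl{[(2R)-2-[(4R,5S)-2,2-dimethyl-5-(prop-2-yn-1-yl)-1,3-dioxolan-4-yl]-2-methylpent-4-en-1-yl]oxy}dimethylsilane
Product: 17 5-[(4S,5R)-5-{(2R)-1-[(tert-butyldimethylsilyl)oxy]-2-methylpent-4-en-2-yl}-2,2-dimethyl-1,3-dioxolan-4-yl]pent-3-yn-2-one, via lithium acetylide 16 (not isolated)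
Conditions: n-BuLi, THF, −78 °C; MeC(O)N(OMe)Me, −78 → 0 °C
Reagents that add atoms: N-methoxy-N-methylacetamide, CC(=O)N(C)OC
Why: Weinreb ketone synthesis, in which acylation of the lithium acetylide stops at the ketone because the tetrahedral chelate survives until work-up.

Step 13
Reactants: 17 5-[(4S,5R)-5-{(2R)-1-[(tert-butyldimethylsilyl)oxy]-2-methylpent-4-en-2-yl}-2,2-dimethyl-1,3-dioxolan-4-yl]pent-3-yn-2-one
Product: 19 (3E)-5-[(4S,5R)-5-{(2R)-1-[(tert-butyldimethylsilyl)oxy]-2-methylpent-4-en-2-yl}-2,2-dimethyl-1,3-dioxolan-4-yl]-3-iodo-4-methylpent-3-en-2-one, via lithium allenolate 18 (not isolated)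
Conditions: Me2CuLi (from MeLi, CuI), THF, −78 °C; I2, −78 °C
Reagents that add atoms: lithium dimethylcuprate, [Li+].C[Cu-]C; iodine, II
Why: Conjugate addition of the cuprate to the ynone puts the methyl group on the β-carbon (later C10) and iodinolysis of the copper allenolate puts iodine on the α-carbon (conjugate addition–electrophilic trapping), and the alkene geometry is of no consequence later.

Step 14
Reactants: 19 (3E)-5-[(4S,5R)-5-{(2R)-1-[(tert-butyldimethylsilyl)oxy]-2-methylpent-4-en-2-yl}-2,2-dimethyl-1,3-dioxolan-4-yl]-3-iodo-4-methylpent-3-en-2-one; 4 tert-butyl (3S)-5-iodo-3-methylpentanoate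
Product: 21 tert-butyl (3R,6Z)-6-acetyl-8-[(4S,5R)-5-{(2R)-1-[(tert-butyldimethylsilyl)oxy]-2-methylpent-4-en-2-yl}-2,2-dimethyl-1,3-dioxolan-4-yl]-3,7-dimethyloct-6-enoate, via alkylzinc iodide 20 (not isolated)
Conditions: 4, Zn dust, LiCl, THF, 40 °C; then 19, Pd(OAc)2 (cat.), SPhos (cat.), THF, 23 → 45 °C
Reagents that add atoms: none
Why: Negishi cross-coupling, in which zinc insertion into the primary iodide tolerates the ester and the alkylzinc couples with the alkenyl iodide at zerovalent palladium carrying a bulky biaryl phosphine, joins C9 to C11.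

Step 15
Reactants: 21 tert-butyl (3R,6Z)-6-acetyl-8-[(4S,5R)-5-{(2R)-1-[(tert-butyldimethylsilyl)oxy]-2-methylpent-4-en-2-yl}-2,2-dimethyl-1,3-dioxolan-4-yl]-3,7-dimethyloct-6-enoate
Product: 22 tert-butyl (3R,6Z)-6-acetyl-8-[(4S,5R)-5-{(2R)-1-[(tert-butyldimethylsilyl)oxy]-2-methyl-4-oxopentan-2-yl}-2,2-dimethyl-1,3-dioxolan-4-yl]-3,7-dimethyloct-6-enoate
Conditions: PdCl2 (cat.), CuCl, O2 (1 atm), DMF/H2O (7:1), 23 °C
Reagents that add atoms: water, O
Why: Tsuji–Wacker oxidation should convert the terminal alkene into the methyl ketone with Markovnikov selectivity, while the tetrasubstituted enone is inert to oxypalladation.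

Step 16
Reactants: 22 tert-butyl (3R,6Z)-6-acetyl-8-[(4S,5R)-5-{(2R)-1-[(tert-butyldimethylsilyl)oxy]-2-methyl-4-oxopentan-2-yl}-2,2-dimethyl-1,3-dioxolan-4-yl]-3,7-dimethyloct-6-enoate
Product: 25 tert-butyl (2S,3R,4R,5S,9R,10S,13R)-19-[(tert-butyldimethylsilyl)oxy]-2,3-(isopropylidenedioxy)-6-oxolabd-7-en-15-oate, via Michael adduct diketone 23 (not isolated), via aldol ketol 24 (not isolated)
Conditions: KOt-Bu (0.3 equiv), t-BuOH/THF (1:1), 0.01 M, 0 → 40 °C
Reagents that add atoms: none
Why: Base equilibrates the ketone enolates, but only the C5 enolate of the C6 ketone can reach the enone, adding to its β-carbon C10 in a 6-exo-trig Michael reaction that closes ring A; the C7 enolate of the resulting 1,5-diketone then attacks the C8 carbonyl (6-exo-trig aldol, enolate exocyclic) and E1cB loss of water gives the C7=C8 enone, closing ring B. The closest known reaction type is the tandem Michael–aldol condensation of Hagemann- and Robinson-type annulations, here run fully intramolecularly. In the chair transition state of the Michael step the cis-fused dioxolane keeps the C2 oxygen equatorial and the C3 oxygen axial, the C4 silyloxymethyl group is axial, and the small C20 methyl takes the axial site on C10 beside it while the bulky C9 terminus stays equatorial, so C10 is set by C2, C3 and C4; the other chair would place the C2 oxygen and the C18 and C20 methyl groups in one syn-triaxial array. C5, α to the C6 ketone, should equilibrate to the trans ring fusion, and C9 should end with the side chain equatorial after axial protonation of the ring B dienolate on the face anti to the C10 methyl. The step needs the Michael addition to win over vinylogous β-elimination of the C2 oxygen, and the aldol to run from C7 to C8 and not from C17 to C6; the pre-folded cis-dioxolane and the quaternary C4 speed the ring closure, and the C6 carbonyl is shielded by the two flanking quaternary carbons C4 and C10.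

Step 17
Reactants: 25 tert-butyl (2S,3R,4R,5S,9R,10S,13R)-19-[(tert-butyldimethylsilyl)oxy]-2,3-(isopropylidenedioxy)-6-oxolabd-7-en-15-oate
Product: 26 tert-butyl (2S,3R,4R,5S,6S,9R,10S,13R)-19-[(tert-butyldimethylsilyl)oxy]-6-hydroxy-2,3-(isopropylidenedioxy)labd-7-en-15-oate
Conditions: NaBH4, CeCl3·7H2O, MeOH, −40 → 0 °C
Reagents that add atoms: none
Why: Luche reduction gives 1,2-reduction of the enone, with hydride expected from the face opposite the axial C19 and C20 groups to give the axial (6S) alcohol, a centre that is removed later.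

Step 18
Reactants: 26 tert-butyl (2S,3R,4R,5S,6S,9R,10S,13R)-19-[(tert-butyldimethylsilyl)oxy]-6-hydroxy-2,3-(isopropylidenedioxy)labd-7-en-15-oate
Product: 27 tert-butyl (2S,3R,4R,5S,6S,9R,10S,13R)-6,19-dihydroxy-2,3-(isopropylidenedioxy)labd-7-en-15-oate
Conditions: n-Bu4NF, THF, 0 → 23 °C
Reagents that add atoms: none
Why: Fluoride-mediated desilylation (Si–F bond formation) frees the primary alcohol and leaves the tert-butyl ester and the acetonide untouched.

Step 19
Reactants: 27 tert-butyl (2S,3R,4R,5S,6S,9R,10S,13R)-6,19-dihydroxy-2,3-(isopropylidenedioxy)labd-7-en-15-oate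
Product: 28 tert-butyl (2S,3R,4R,5S,6S,9R,10S,13R)-6,19-diacetoxy-2,3-(isopropylidenedioxy)labd-7-en-15-oate
Conditions: Ac2O, DMAP, pyridine, 23 → 50 °C
Reagents that add atoms: acetic anhydride, CC(=O)OC(C)=O
Why: DMAP-catalysed acylation should esterify both the primary C19 hydroxyl and the hindered allylic C6 hydroxyl, installing the acetate of the target and the leaving group for deoxygenation in one step.

Step 20
Reactants: 28 tert-butyl (2S,3R,4R,5S,6S,9R,10S,13R)-6,19-diacetoxy-2,3-(isopropylidenedioxy)labd-7-en-15-oate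
Product: 29 tert-butyl (2S,3R,4R,5S,9R,10S,13R)-19-acetoxy-2,3-(isopropylidenedioxy)labd-7-en-15-oate
Conditions: Pd(PPh3)4 (cat.), n-Bu3SnH, THF, 23 → 50 °C
Reagents that add atoms: none
Why: Zerovalent palladium ionises only the allylic C6 acetate (Tsuji–Trost-type π-allyl formation) and the hydride transferred from tin should be delivered to the less substituted allyl terminus C6, which keeps the trisubstituted C7=C8 bond and leaves the primary acetate untouched.

Step 21
Reactants: 29 tert-butyl (2S,3R,4R,5S,9R,10S,13R)-19-acetoxy-2,3-(isopropylidenedioxy)labd-7-en-15-oate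
Product: 30 (2S,3R,4R,5S,9R,10S,13R)-19-acetoxy-2,3-dihydroxylabd-7-en-15-oic acid (target)
Conditions: CF3CO2H/CH2Cl2/H2O (20:78:2), 0 → 23 °C
Reagents that add atoms: none
Why: Aqueous trifluoroacetic acid hydrolyses the acetonide and cleaves the tert-butyl ester by the E1 (isobutene) pathway, while the primary acetate survives and cannot migrate to the C3 hydroxyl because the two groups are trans-diaxial.

## Compound list

1 | (S)-5-methoxy-3-methyl-5-oxopentanoic acid | COC(=O)C[C@@H](C)CC(=O)O | starting material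
2 | 1-tert-butyl 5-methyl (3R)-3-methylpentanedioate | COC(=O)C[C@@H](C)CC(=O)OC(C)(C)C | intermediate
3 | tert-butyl (3R)-5-hydroxy-3-methylpentanoate | OCC[C@@H](C)CC(=O)OC(C)(C)C | intermediate
4 | tert-butyl (3S)-5-iodo-3-methylpentanoate | ICC[C@@H](C)CC(=O)OC(C)(C)C | intermediate
5 | diethyl (2R)-2-hydroxybutanedioate | CCOC(=O)[C@H](O)CC(=O)OCC | starting material
6 | dilithium alkoxide enolate of 5 (not isolated) | CCOC(=O)[C@H]([O-])C=C([O-])OCC.[Li+].[Li+] | intermediate
7 | diethyl (2R,3S)-2-hydroxy-3-methylbutanedioate | CCOC(=O)[C@H](O)[C@H](C)C(=O)OCC | intermediate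
8 | dilithium alkoxide enolate of 7 (not isolated) | CCOC(=O)[C@H]([O-])C(C)=C([O-])OCC.[Li+].[Li+] | intermediate
9 | diethyl (2R,3S)-2-hydroxy-3-methyl-3-(prop-2-en-1-yl)butanedioate | CCOC(=O)[C@H](O)[C@](C)(CC=C)C(=O)OCC | intermediate
10 | diethyl (2R,3S)-2-[(2-methoxypropan-2-yl)oxy]-3-methyl-3-(prop-2-en-1-yl)butanedioate | CCOC(=O)[C@H](OC(C)(C)OC)[C@](C)(CC=C)C(=O)OCC | intermediate
11 | ethyl (2S,3R)-3-[(2-methoxypropan-2-yl)oxy]-2-methyl-4-oxo-2-(prop-2-en-1-yl)butanoate | O=C[C@H](OC(C)(C)OC)[C@](C)(CC=C)C(=O)OCC | intermediate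
12 | ethyl (2S,3R,4S)-4-hydroxy-3-[(2-methoxypropan-2-yl)oxy]-2-methyl-2-(prop-2-en-1-yl)hept-6-ynoate | C#CC[C@H](O)[C@H](OC(C)(C)OC)[C@](C)(CC=C)C(=O)OCC | intermediate
13 | (2R,3R,4S)-3-[(2-methoxypropan-2-yl)oxy]-2-methyl-2-(prop-2-en-1-yl)hept-6-yne-1,4-diol | C#CC[C@H](O)[C@H](OC(C)(C)OC)[C@](C)(CC=C)CO | intermediate
14 | (2R,3R,4S)-1-[(tert-butyldimethylsilyl)oxy]-3-[(2-methoxypropan-2-yl)oxy]-2-methyl-2-(prop-2-en-1-yl)hept-6-yn-4-ol | C#CC[C@H](O)[C@H](OC(C)(C)OC)[C@](C)(CC=C)CO[Si](C)(C)C(C)(C)C | intermediate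
15 | tert-butyl{[(2R)-2-[(4R,5S)-2,2-dimethyl-5-(prop-2-yn-1-yl)-1,3-dioxolan-4-yl]-2-methylpent-4-en-1-yl]oxy}dimethylsilane | C#CC[C@@H]1OC(C)(C)O[C@@H]1[C@](C)(CC=C)CO[Si](C)(C)C(C)(C)C | intermediate
16 | lithium acetylide of 15 (not isolated) | [Li+].[C-]#CC[C@@H]1OC(C)(C)O[C@@H]1[C@](C)(CC=C)CO[Si](C)(C)C(C)(C)C | intermediate
17 | 5-[(4S,5R)-5-{(2R)-1-[(tert-butyldimethylsilyl)oxy]-2-methylpent-4-en-2-yl}-2,2-dimethyl-1,3-dioxolan-4-yl]pent-3-yn-2-one | CC(=O)C#CC[C@@H]1OC(C)(C)O[C@@H]1[C@](C)(CC=C)CO[Si](C)(C)C(C)(C)C | intermediate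
18 | lithium allenolate from methyl transfer to 17, 4-methylpenta-2,3-dien-2-olate with the dioxolanylmethyl group on C4 (not isolated) | [Li+].CC([O-])=C=C(C)C[C@@H]1OC(C)(C)O[C@@H]1[C@](C)(CC=C)CO[Si](C)(C)C(C)(C)C | intermediate
19 | (3E)-5-[(4S,5R)-5-{(2R)-1-[(tert-butyldimethylsilyl)oxy]-2-methylpent-4-en-2-yl}-2,2-dimethyl-1,3-dioxolan-4-yl]-3-iodo-4-methylpent-3-en-2-one | CC(=O)/C(I)=C(/C)C[C@@H]1OC(C)(C)O[C@@H]1[C@](C)(CC=C)CO[Si](C)(C)C(C)(C)C | intermediate
20 | [(3S)-5-tert-butoxy-3-methyl-5-oxopentyl]zinc iodide (not isolated) | I[Zn]CC[C@@H](C)CC(=O)OC(C)(C)C | intermediate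
21 | tert-butyl (3R,6Z)-6-acetyl-8-[(4S,5R)-5-{(2R)-1-[(tert-butyldimethylsilyl)oxy]-2-methylpent-4-en-2-yl}-2,2-dimethyl-1,3-dioxolan-4-yl]-3,7-dimethyloct-6-enoate | CC(=O)/C(CC[C@@H](C)CC(=O)OC(C)(C)C)=C(/C)C[C@@H]1OC(C)(C)O[C@@H]1[C@](C)(CC=C)CO[Si](C)(C)C(C)(C)C | intermediate
22 | tert-butyl (3R,6Z)-6-acetyl-8-[(4S,5R)-5-{(2R)-1-[(tert-butyldimethylsilyl)oxy]-2-methyl-4-oxopentan-2-yl}-2,2-dimethyl-1,3-dioxolan-4-yl]-3,7-dimethyloct-6-enoate | CC(=O)/C(CC[C@@H](C)CC(=O)OC(C)(C)C)=C(/C)C[C@@H]1OC(C)(C)O[C@@H]1[C@](C)(CC(C)=O)CO[Si](C)(C)C(C)(C)C | intermediate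
23 | Michael adduct: ring A 1,5-diketone with acetyl on C5 and the 3-oxobutan-2-yl arm (C9, C8, C17, carrying the side chain) on C10; (2S,3R,4R,5S,9S,10S,13R) in labdane numbering (not isolated) | CC(C)(C)[Si](C)(C)OC[C@@]1(C)[C@@H](C(C)=O)[C@](C)([C@H](CC[C@@H](C)CC(=O)OC(C)(C)C)C(C)=O)C[C@@H]2OC(C)(C)O[C@H]12 | intermediate
24 | aldol ketol: tert-butyl 19-[(tert-butyldimethylsilyl)oxy]-8-hydroxy-2,3-(isopropylidenedioxy)-6-oxolabdan-15-oate, either C8 epimer, otherwise (2S,3R,4R,5S,9S,10S,13R) (not isolated) | CC(C)(C)[Si](C)(C)OC[C@@]1(C)[C@H]2C(=O)CC(C)(O)[C@@H](CC[C@@H](C)CC(=O)OC(C)(C)C)[C@]2(C)C[C@@H]3OC(C)(C)O[C@H]13 | intermediate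
25 | tert-butyl (2S,3R,4R,5S,9R,10S,13R)-19-[(tert-butyldimethylsilyl)oxy]-2,3-(isopropylidenedioxy)-6-oxolabd-7-en-15-oate | CC(C)(C)[Si](C)(C)OC[C@@]1(C)[C@H]2C(=O)C=C(C)[C@@H](CC[C@@H](C)CC(=O)OC(C)(C)C)[C@]2(C)C[C@@H]3OC(C)(C)O[C@H]13 | intermediate
26 | tert-butyl (2S,3R,4R,5S,6S,9R,10S,13R)-19-[(tert-butyldimethylsilyl)oxy]-6-hydroxy-2,3-(isopropylidenedioxy)labd-7-en-15-oate | CC(C)(C)[Si](C)(C)OC[C@@]1(C)[C@H]2[C@@H](O)C=C(C)[C@@H](CC[C@@H](C)CC(=O)OC(C)(C)C)[C@]2(C)C[C@@H]3OC(C)(C)O[C@H]13 | intermediate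
27 | tert-butyl (2S,3R,4R,5S,6S,9R,10S,13R)-6,19-dihydroxy-2,3-(isopropylidenedioxy)labd-7-en-15-oate | OC[C@@]1(C)[C@H]2[C@@H](O)C=C(C)[C@@H](CC[C@@H](C)CC(=O)OC(C)(C)C)[C@]2(C)C[C@@H]3OC(C)(C)O[C@H]13 | intermediate
28 | tert-butyl (2S,3R,4R,5S,6S,9R,10S,13R)-6,19-diacetoxy-2,3-(isopropylidenedioxy)labd-7-en-15-oate | CC(=O)OC[C@@]1(C)[C@H]2[C@@H](OC(C)=O)C=C(C)[C@@H](CC[C@@H](C)CC(=O)OC(C)(C)C)[C@]2(C)C[C@@H]3OC(C)(C)O[C@H]13 | intermediate
29 | tert-butyl (2S,3R,4R,5S,9R,10S,13R)-19-acetoxy-2,3-(isopropylidenedioxy)labd-7-en-15-oate | CC(=O)OC[C@@]1(C)[C@H]2CC=C(C)[C@@H](CC[C@@H](C)CC(=O)OC(C)(C)C)[C@]2(C)C[C@@H]3OC(C)(C)O[C@H]13 | intermediate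
30 | (2S,3R,4R,5S,9R,10S,13R)-19-acetoxy-2,3-dihydroxylabd-7-en-15-oic acid | CC(=O)OC[C@@]1(C)[C@H]2CC=C(C)[C@@H](CC[C@@H](C)CC(=O)O)[C@]2(C)C[C@H](O)[C@@H]1O | target

## Step count and risks

Total step count: 21. Longest linear sequence: 18 steps (steps 4 to 21, from diethyl (R)-malate); the side-chain branch (steps 1 to 3) joins at step 14.

Steps most likely to fail:

1. Step 16 (key step). The Michael addition to the tetrasubstituted enone may be slow, so that γ-deprotonation at C1 followed by vinylogous β-elimination of the C2 oxygen, aldol closure in the wrong sense (C17 onto C6), or incomplete equilibration at C9 can compete. Fallback: setting out from 22, the cascade is split into a silyl-mediated Mukaiyama–Michael addition and a separate condensation. tert-Butyldimethylsilyl triflate and triethylamine in CH2Cl2 (−78 → 23 °C) form the silyl enol ethers in situ and activate the enone, which should close ring A and give the C8 silyl enol ether F1. Brief hydrolysis (aq. HCl, THF, 0 °C) then gives the diketone 23 as an isolated compound. Aldol condensation of 23 with KOH in methanol or pyrrolidinium acetate returns to the route at 25.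

2. Step 13. The copper allenolate may be protonated instead of iodinated, or iodine may be consumed by the terminal alkene, so that the β-methyl enone forms instead of the iodo enone. Fallback: setting out from 17, the cuprate adduct is trapped with chlorotrimethylsilane (Me2CuLi, Me3SiCl, THF, −78 °C) and isolated as the trimethylsilyl allenyl ether F2. Electrophilic iodination of F2 at its central allene carbon with N-iodosuccinimide (CH2Cl2, −40 °C) in a separate operation returns to the route at 19.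

3. Step 20. Hydride may be delivered to the tertiary allyl terminus C8, which moves the double bond to C6=C7, or ionisation of the hindered axial acetate may be sluggish. Fallback: a radical deoxygenation setting out from 26. The C6 alkoxide (NaH, THF) is converted with CS2 and MeI into the S-methyl xanthate F3. Barton–McCombie reduction (n-Bu3SnH, AIBN, toluene, 90 °C), in which the allyl radical should take hydrogen at the less hindered C6, gives the silyl ether F4. n-Bu4NF then frees the primary alcohol F5, and acetylation (Ac2O, DMAP, pyridine) returns to the route at 29.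

## Further compounds

F1 | step 16 | ring A Michael product as the C8 tert-butyldimethylsilyl enol ether (C9=C8 enol ether, C6 ketone free), otherwise as 23 | CC(C)(C)[Si](C)(C)OC[C@@]1(C)[C@@H](C(C)=O)[C@](C)(C(CC[C@@H](C)CC(=O)OC(C)(C)C)=C(C)O[Si](C)(C)C(C)(C)C)C[C@@H]2OC(C)(C)O[C@H]12
F2 | step 13 | trimethylsilyl allenyl ether of the cuprate adduct of 17 (2-trimethylsilyloxy-4-methylpenta-2,3-diene with the dioxolanylmethyl group on C4) | CC(O[Si](C)(C)C)=C=C(C)C[C@@H]1OC(C)(C)O[C@@H]1[C@](C)(CC=C)CO[Si](C)(C)C(C)(C)C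
F3 | step 20 | O-(6S)-labd-7-en-6-yl S-methyl dithiocarbonate of 26 (C19 silyl ether, acetonide and tert-butyl ester retained) | CC(C)(C)[Si](C)(C)OC[C@@]1(C)[C@H]2[C@@H](OC(=S)SC)C=C(C)[C@@H](CC[C@@H](C)CC(=O)OC(C)(C)C)[C@]2(C)C[C@@H]3OC(C)(C)O[C@H]13
F4 | step 20 | tert-butyl (2S,3R,4R,5S,9R,10S,13R)-19-[(tert-butyldimethylsilyl)oxy]-2,3-(isopropylidenedioxy)labd-7-en-15-oate | CC(C)(C)[Si](C)(C)OC[C@@]1(C)[C@H]2CC=C(C)[C@@H](CC[C@@H](C)CC(=O)OC(C)(C)C)[C@]2(C)C[C@@H]3OC(C)(C)O[C@H]13
F5 | step 20 | tert-butyl (2S,3R,4R,5S,9R,10S,13R)-19-hydroxy-2,3-(isopropylidenedioxy)labd-7-en-15-oate | OC[C@@]1(C)[C@H]2CC=C(C)[C@@H](CC[C@@H](C)CC(=O)OC(C)(C)C)[C@]2(C)C[C@@H]3OC(C)(C)O[C@H]13
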